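**Retrosynthetic overview**
1. Target 11 ⇐ MOM ether 10 (deprotection) ⇐ catechol-isoflavone 7 + prenal 8: the dimethylpyran ring is made last, by condensation and oxa-6π closure through a dearomatised o-quinone methide.
2. 7 ⇐ enaminone 3 + 3-methoxy-o-benzoquinone 5, made by oxidative dearomatisation of 3-methoxycatechol 4: one operation forms the C3–C1' bond and the γ-pyrone ring (Michael addition, re-aromatisation, annulation).
3. 3 ⇐ 2,4-dihydroxyacetophenone 1 (4-O-MOM, then DMF-DMA).
4. Ring order: the two benzene rings are bought; γ-pyrone ring in step 3; 2H-pyran (chromene) ring in step 4.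

Assumption: the target SMILES has no stereocentre and no stereogenic double bond, so the compound is achiral and no enantiocontrol is needed.

**Step 1**
Reactants: 1 2,4-dihydroxyacetophenone
Product: 2 1-[2-hydroxy-4-(methoxymethoxy)phenyl]ethanone
Conditions: MOMCl (1.1 equiv), K2CO3 (2 equiv), acetone, 0 °C → rt
Reagents that add atoms: chloromethyl methyl ether (MOMCl), COCCl
Why: Williamson-type O-alkylation in which the 2-OH is tied up in a hydrogen bond to the ketone, so only the 4-OH is etherified.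

**Step 2**
Reactants: 2 1-[2-hydroxy-4-(methoxymethoxy)phenyl]ethanone
Product: 3 (E)-3-(dimethylamino)-1-[2-hydroxy-4-(methoxymethoxy)phenyl]prop-2-en-1-one
Conditions: DMF-DMA (2.5 equiv), toluene, 95 °C
Reagents that add atoms: N,N-dimethylformamide dimethyl acetal (DMF-DMA), CN(C)C(OC)OC
Why: Aminomethylenation of the methyl ketone (enaminone condensation) gives the thermodynamic E-enaminone, and the MOM ether prevents O-methylation of the 4-oxygen.

**Step 3**
Reactants: 3 (E)-3-(dimethylamino)-1-[2-hydroxy-4-(methoxymethoxy)phenyl]prop-2-en-1-one; 4 3-methoxycatechol (3-methoxybenzene-1,2-diol)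
Product: 7 3-(3,4-dihydroxy-5-methoxyphenyl)-7-(methoxymethoxy)-4H-chromen-4-one, via 3-methoxy-1,2-benzoquinone 5 (not isolated), via 2-(3,4-dihydroxy-5-methoxyphenyl)-3-(dimethylamino)-1-[2-hydroxy-4-(methoxymethoxy)phenyl]prop-2-en-1-one 6 (not isolated)
Conditions: 4 (1.2 equiv), Ag2O (2.5 equiv), Na2SO4, Et2O, 0 °C, dark, 15 min; cold filtrate added dropwise to 3, AcOH (3 equiv), CH2Cl2, −20 °C → rt, Ar
Reagents that add atoms: none
Why: Proposed new method: Ag2O dehydrogenates the catechol to the non-aromatic o-quinone 5, whose C5 (the unsubstituted β-carbon of the C1 enone; the 3-OMe pushes electron density onto C4 and C6, not C5) accepts the nucleophilic α-carbon of enaminone 3 in a Nenitzescu-type Michael addition; tautomerisation re-aromatises the ring to α-aryl enaminone 6, the intermediate of the deoxybenzoin/DMF-DMA isoflavone synthesis, which closes by attack of the 2-OH on the β-carbon with loss of Me2NH (trapped by AcOH); the closest known reaction types are the Nenitzescu quinone–enaminone addition, Michael additions of carbon nucleophiles to in-situ-generated o-quinones, and electrophile-triggered chromone annulation of o-hydroxyaryl enaminones.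

**Step 4**
Reactants: 7 3-(3,4-dihydroxy-5-methoxyphenyl)-7-(methoxymethoxy)-4H-chromen-4-one; 8 3-methylbut-2-enal (prenal)
Product: 10 3-(8-hydroxy-7-methoxy-2,2-dimethyl-2H-chromen-5-yl)-7-(methoxymethoxy)-4H-chromen-4-one, via 3-[(6Z)-4-hydroxy-3-methoxy-6-(3-methylbut-2-en-1-ylidene)-5-oxocyclohexa-1,3-dien-1-yl]-7-(methoxymethoxy)-4H-chromen-4-one 9 (not isolated)
Conditions: 8 (3 equiv), ethylenediammonium diacetate (20 mol %), toluene, 110 °C (sealed tube), Ar
Reagents that add atoms: none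
Why: Knoevenagel-type condensation of the prenal iminium at C2', the only free carbon ortho to a phenolic OH (the 4'-OH has no free ortho position and the A-ring oxygen is capped as MOM), gives the dearomatised o-quinone methide 9, which closes irreversibly by oxa-6π electrocyclisation to the 2,2-dimethyl-2H-chromene, while attack at C6' is reversible and unproductive.

**Step 5**
Reactants: 10 3-(8-hydroxy-7-methoxy-2,2-dimethyl-2H-chromen-5-yl)-7-(methoxymethoxy)-4H-chromen-4-one
Product: 11 7-hydroxy-3-(8-hydroxy-7-methoxy-2,2-dimethyl-2H-chromen-5-yl)-4H-chromen-4-one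
Conditions: 3 M aq. HCl, MeOH, 50 °C
Reagents that add atoms: none
Why: Acid hydrolysis of the MOM acetal frees the 7-OH, and 2,2-dimethyl-2H-chromenes, aryl methyl ethers and the chromone tolerate dilute HCl/MeOH at this temperature.

**Compound list**
1 | 2,4-dihydroxyacetophenone | CC(=O)c1ccc(O)cc1O | starting material
2 | 1-[2-hydroxy-4-(methoxymethoxy)phenyl]ethanone | CC(=O)c1ccc(OCOC)cc1O | intermediate
3 | (E)-3-(dimethylamino)-1-[2-hydroxy-4-(methoxymethoxy)phenyl]prop-2-en-1-one | CN(C)/C=C/C(=O)c1ccc(OCOC)cc1O | intermediate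
4 | 3-methoxycatechol (3-methoxybenzene-1,2-diol) | COc1cccc(O)c1O | starting material
5 | 3-methoxy-1,2-benzoquinone (3-methoxycyclohexa-3,5-diene-1,2-dione) | COC1=CC=CC(=O)C1=O | intermediate (not isolated)
6 | 2-(3,4-dihydroxy-5-methoxyphenyl)-3-(dimethylamino)-1-[2-hydroxy-4-(methoxymethoxy)phenyl]prop-2-en-1-one (alkene geometry not defined) | CN(C)C=C(C(=O)c1ccc(OCOC)cc1O)c1cc(O)c(O)c(OC)c1 | intermediate (not isolated)
7 | 3-(3,4-dihydroxy-5-methoxyphenyl)-7-(methoxymethoxy)-4H-chromen-4-one | COCOc1ccc2c(c1)occ(-c1cc(O)c(O)c(OC)c1)c2=O | intermediate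
8 | 3-methylbut-2-enal (prenal) | CC(C)=CC=O | starting material
9 | 3-[(6Z)-4-hydroxy-3-methoxy-6-(3-methylbut-2-en-1-ylidene)-5-oxocyclohexa-1,3-dien-1-yl]-7-(methoxymethoxy)-4H-chromen-4-one (o-quinone methide) | CC(C)=C\C=C1/C(=O)C(O)=C(OC)C=C1c1coc2cc(OCOC)ccc2c1=O | intermediate (not isolated)
10 | 3-(8-hydroxy-7-methoxy-2,2-dimethyl-2H-chromen-5-yl)-7-(methoxymethoxy)-4H-chromen-4-one | COCOc1ccc2c(c1)occ(-c1cc(OC)c(O)c3c1C=CC(C)(C)O3)c2=O | intermediate
11 | 7-hydroxy-3-(8-hydroxy-7-methoxy-2,2-dimethyl-2H-chromen-5-yl)-4H-chromen-4-one | COc1cc(-c2coc3cc(O)ccc3c2=O)c2c(c1O)OC(C)(C)C=C2 | target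

**Totals**
Total step count: 5. Longest linear sequence: 5 (1 → 2 → 3 → 7 → 10 → 11); 4 enters at step 3 and 8 at step 4.

**Steps most likely to fail, with fallbacks**

Step 3 (quinone stability, site of attack on 5, over-oxidation of 7). The fallback sets out from 3, 4 and 8 and comes back at 10, so it also replaces step 4. Iodine-triggered cyclisation of 3 (I2, CHCl3, rt) gives 3-iodo-7-(methoxymethoxy)-4H-chromen-4-one F1. Separately, 4 and 8 are condensed under the ethylenediammonium diacetate conditions at the unhindered C6 of 4 to give 7-methoxy-2,2-dimethyl-2H-chromen-8-ol F2. Bromination para to the free phenol (NBS, MeCN, −20 °C) gives 5-bromo-7-methoxy-2,2-dimethyl-2H-chromen-8-ol F3. Miyaura borylation (B2pin2, Pd(dppf)Cl2, KOAc, dioxane, 80 °C) gives 7-methoxy-2,2-dimethyl-5-(4,4,5,5-tetramethyl-1,3,2-dioxaborolan-2-yl)-2H-chromen-8-ol F4. Suzuki–Miyaura coupling of F4 with F1 (Pd(dppf)Cl2, K3PO4, dioxane/H2O, 70 °C) delivers 10.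

Step 4 (C2' is hindered by the neighbouring chromone; C6' competes reversibly). The fallback sets out from 7 and comes back at 10. The less hindered 3'-OH of 7 (the 4'-OH is flanked on both sides) is etherified with 3-chloro-3-methylbut-1-yne (DBU, cat. CuCl2, MeCN, 0 °C) to give 3-[4-hydroxy-3-methoxy-5-(2-methylbut-3-yn-2-yloxy)phenyl]-7-(methoxymethoxy)-4H-chromen-4-one F5. Heating F5 (xylene, 140 °C) triggers the aryl propargyl ether Claisen rearrangement, [1,5]-H shift and oxa-6π closure. The rearrangement can only reach C2', because the other ortho carbon carries the 4'-OH, and the product is 10.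

Step 5 (acid in the presence of the electron-rich chromene phenol). The fallback sets out from 1 and comes back at 11, carrying the 7-oxygen as a fluoride-labile silyl ether. Silylation of 1 (TIPSCl, imidazole, DMF, 0 °C) gives 1-[2-hydroxy-4-(triisopropylsilyloxy)phenyl]ethanone F6. DMF-DMA as in step 2 gives (E)-3-(dimethylamino)-1-[2-hydroxy-4-(triisopropylsilyloxy)phenyl]prop-2-en-1-one F7. Coupling with 5 (from 4) as in step 3 gives 3-(3,4-dihydroxy-5-methoxyphenyl)-7-(triisopropylsilyloxy)-4H-chromen-4-one F8. Chromenylation with 8 as in step 4 gives 3-(8-hydroxy-7-methoxy-2,2-dimethyl-2H-chromen-5-yl)-7-(triisopropylsilyloxy)-4H-chromen-4-one F9. TBAF/AcOH (THF, 0 °C) then gives 11 without any acid step.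

**Further compounds**
F1 | step 3 | 3-iodo-7-(methoxymethoxy)-4H-chromen-4-one | COCOc1ccc2c(c1)occ(I)c2=O
F2 | step 3 | 7-methoxy-2,2-dimethyl-2H-chromen-8-ol | COc1ccc2c(c1O)OC(C)(C)C=C2
F3 | step 3 | 5-bromo-7-methoxy-2,2-dimethyl-2H-chromen-8-ol | COc1cc(Br)c2c(c1O)OC(C)(C)C=C2
F4 | step 3 | 7-methoxy-2,2-dimethyl-5-(4,4,5,5-tetramethyl-1,3,2-dioxaborolan-2-yl)-2H-chromen-8-ol | COc1cc(B3OC(C)(C)C(C)(C)O3)c2c(c1O)OC(C)(C)C=C2
F5 | step 4 | 3-[4-hydroxy-3-methoxy-5-(2-methylbut-3-yn-2-yloxy)phenyl]-7-(methoxymethoxy)-4H-chromen-4-one | COCOc1ccc2c(c1)occ(-c1cc(OC)c(O)c(OC(C)(C)C#C)c1)c2=O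
F6 | step 5 | 1-[2-hydroxy-4-(triisopropylsilyloxy)phenyl]ethanone | CC(=O)c1ccc(O[Si](C(C)C)(C(C)C)C(C)C)cc1O
F7 | step 5 | (E)-3-(dimethylamino)-1-[2-hydroxy-4-(triisopropylsilyloxy)phenyl]prop-2-en-1-one | CN(C)/C=C/C(=O)c1ccc(O[Si](C(C)C)(C(C)C)C(C)C)cc1O
F8 | step 5 | 3-(3,4-dihydroxy-5-methoxyphenyl)-7-(triisopropylsilyloxy)-4H-chromen-4-one | COc1cc(-c2coc3cc(O[Si](C(C)C)(C(C)C)C(C)C)ccc3c2=O)cc(O)c1O
F9 | step 5 | 3-(8-hydroxy-7-methoxy-2,2-dimethyl-2H-chromen-5-yl)-7-(triisopropylsilyloxy)-4H-chromen-4-one | COc1cc(-c2coc3cc(O[Si](C(C)C)(C(C)C)C(C)C)ccc3c2=O)c2c(c1O)OC(C)(C)C=C2
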